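Ring A of this ent-labdane is disconnected at C1–C2 and C3–C4 (labdane numbering). What remains is the ring of (S)-carvone: its isopropenyl group is C4 with C18/C19, its stereocentre is C5, and its α′-carbon is made into quaternary C10 bearing C20 and a formyl group (C1). A hydrogen-atom-transfer radical–polar crossover annulation with acrolein (C2, C3) closes ring A in one operation; it exploits the gem-dimethyl C4 beside C5, which is exactly the Markovnikov hydrogen-atom adduct of the isopropenyl group. The carvone enone then carries the side chain to C9 by alkylative carbonyl transposition and reductive allylic transposition; C17 is oxidised last.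

Key step: step 4

Remark: C1–C20 in the text are labdane positions; centres that later steps erase (the methyl-bearing carbon of 3, C1/C2 of 8, the carbinol carbon of 14) are carried as mixtures.

Step 1
Reactants: 1 (S)-(+)-carvone
Product: 3 6-methylcarvone (5S)-2,6-dimethyl-5-(prop-1-en-2-yl)cyclohex-2-en-1-one as its C6 epimers, via lithium dienolate 2 (not isolated)
Conditions: LiN(CHMe2)2, THF, −78 °C; MeI, −78 → 0 °C
Reagents that add atoms: iodomethane CI
Why: Kinetic α′-deprotonation of the enone and C-methylation of the cross-conjugated lithium dienolate (enolate alkylation) should install C20; the new centre need not be controlled because step 2 planarises it again.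

Step 2
Reactants: 3 6-methylcarvone
Product: 5 (5R,6S)-6-(hydroxymethyl)-2,6-dimethyl-5-(prop-1-en-2-yl)cyclohex-2-en-1-one, via lithium enolate 4 (not isolated)
Conditions: LiN(CHMe2)2, THF, −78 °C; CH2O gas (cracked paraformaldehyde), −78 °C; AcOH quench at −78 °C
Reagents that add atoms: formaldehyde C=O
Why: Re-enolisation at the same carbon and aldol addition to monomeric formaldehyde (hydroxymethylation) should bring the electrophile in anti to the neighbouring isopropenyl group, so CH2OH (future C1) ends trans and the methyl C20 cis to it, which sets quaternary C10 by 1,2-induction from C5.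

Step 3
Reactants: 5 (5R,6S)-6-(hydroxymethyl)-2,6-dimethyl-5-(prop-1-en-2-yl)cyclohex-2-en-1-one
Product: 6 (1S,6R)-1,3-dimethyl-2-oxo-6-(prop-1-en-2-yl)cyclohex-3-ene-1-carbaldehyde
Conditions: Dess–Martin periodinane, NaHCO3, CH2Cl2, 0 °C → rt
Reagents that add atoms: none
Why: Dess–Martin oxidation of the neopentyl primary alcohol under buffered, non-nucleophilic conditions should give the non-enolisable β-keto aldehyde without retro-aldol or retro-Claisen loss of C1.

Step 4
Reactants: 6 (1S,6R)-1,3-dimethyl-2-oxo-6-(prop-1-en-2-yl)cyclohex-3-ene-1-carbaldehyde; 7 acrolein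
Product: 8 (4aR,8aS)-1-hydroxy-4,4,7,8a-tetramethyl-8-oxo-1,2,3,4,4a,5,8,8a-octahydronaphthalene-2-carbaldehyde (C1/C2 epimers)
Conditions: Fe(acac)3 (0.5 equiv), PhSiH3, EtOH/ethylene glycol, 0 °C → rt, acrolein in excess added slowly
Reagents that add atoms: none
Why: The hydride formed from Fe(acac)3 and PhSiH3 transfers a hydrogen atom to the CH2 terminus of the isopropenyl group (Markovnikov MHAT), so C4 becomes a tertiary radical that already carries both methyl groups; it adds to the β-carbon of acrolein (Giese addition, C3–C4), divalent iron reduces the α-formyl radical to an enolate (radical–polar crossover), and the enolate adds to the neighbouring aldehyde carbon C1 (aldol addition, C1–C2). The closest known reaction type is the Fe(acac)3/PhSiH3 radical conjugate addition–aldol annulation of alkenyl carbonyl compounds with enals and enones. Ring A closes in a 6-(enolexo)-exo-trig aldol addition through a chair transition state. No lasting stereocentre is made: the trans ring fusion is already fixed by the trans C1 and C4 arms on C10 and C5 (both equatorial on ring B), and the C1 carbinol and C2 formyl centres arise as a mixture that steps 5 to 7 erase. The step needs hydrogen-atom transfer to the electron-rich 1,1-disubstituted alkene instead of the electron-poor C7=C8 enone, and aldol capture of the enolate before ethanol protonates it. The polarity match of the hydride donor secures the first, and the second rests on the non-enolisable aldehyde held in six-membered reach of the enolate, with excess acrolein so that reduction of the radical does not compete.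

Step 5
Reactants: 8 (4aR,8aS)-1-hydroxy-4,4,7,8a-tetramethyl-8-oxo-1,2,3,4,4a,5,8,8a-octahydronaphthalene-2-carbaldehyde
Product: 9 (4aR,8aR)-4,4,7,8a-tetramethyl-8-oxo-3,4,4a,5,8,8a-hexahydronaphthalene-2-carbaldehyde
Conditions: p-TsOH·H2O (cat.), benzene, 80 °C
Reagents that add atoms: none
Why: Acid-catalysed aldol dehydration through the enol can only run towards C2 because C10 is quaternary, and it should merge all C1/C2 epimers into one enal.

Step 6
Reactants: 9 (4aR,8aR)-4,4,7,8a-tetramethyl-8-oxo-3,4,4a,5,8,8a-hexahydronaphthalene-2-carbaldehyde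
Product: 10 (4aR,8aR)-2,5,5,8a-tetramethyl-4a,5,6,8a-tetrahydronaphthalen-1(4H)-one
Conditions: RhCl3·3H2O (5 mol %), dppp (10 mol %), diglyme, 162 °C
Reagents that add atoms: none
Why: Tsuji–Wilkinson decarbonylation (oxidative addition into the formyl C–H, CO extrusion, reductive elimination) should remove the activating formyl carbon, and any migration of the ring A alkene is harmless because step 7 saturates it.

Step 7
Reactants: 10 (4aR,8aR)-2,5,5,8a-tetramethyl-4a,5,6,8a-tetrahydronaphthalen-1(4H)-one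
Product: 11 (4aR,8aR)-2,5,5,8a-tetramethyl-4a,5,6,7,8,8a-hexahydronaphthalen-1(4H)-one
Conditions: H2 (1 atm), RhCl(PPh3)3 (5 mol %), benzene, rt
Reagents that add atoms: none
Why: Homogeneous hydrogenation with RhCl(PPh3)3 should reduce the cis-disubstituted ring A alkene and leave the trisubstituted, conjugated C7=C8 alkene alone (steric chemoselectivity, as in the selective reduction of the isopropenyl group of carvone).

Step 8
Reactants: 11 (4aR,8aR)-2,5,5,8a-tetramethyl-4a,5,6,7,8,8a-hexahydronaphthalen-1(4H)-one; 12 (4-bromobut-1-yn-1-yl)trimethylsilane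
Product: 14 (4aR,8aR)-2,5,5,8a-tetramethyl-1-[4-(trimethylsilyl)but-3-yn-1-yl]-1,4,4a,5,6,7,8,8a-octahydronaphthalen-1-ol (carbinol centre undefined), via Grignard reagent 13 (not isolated)
Conditions: 12, Mg, THF, rt; anhydrous CeCl3, THF, −78 °C; 11, −78 → 0 °C; H2O
Reagents that add atoms: none
Why: Grignard formation and transmetalation with CeCl3 to the alkylcerium dichloride should give clean 1,2-addition to the hindered, non-enolisable enone carbonyl C9 (organocerium addition); the carbinol configuration is irrelevant because step 9 removes it.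

Step 9
Reactants: 14 (4aR,8aR)-2,5,5,8a-tetramethyl-1-[4-(trimethylsilyl)but-3-yn-1-yl]-1,4,4a,5,6,7,8,8a-octahydronaphthalen-1-ol
Product: 15 (4aR,8aR)-3,4a,8,8-tetramethyl-4-[4-(trimethylsilyl)but-3-yn-1-yl]-4a,5,6,7,8,8a-hexahydronaphthalen-2(1H)-one
Conditions: pyridinium chlorochromate (C5H5NH)[CrO3Cl], 4 Å MS, CH2Cl2, rt
Reagents that add atoms: pyridinium chlorochromate [O-][Cr](=O)(=O)Cl.c1cc[nH+]cc1 (supplies the C7 oxygen)
Why: Babler–Dauben oxidative 1,3-transposition: the tertiary allylic chromate ester should undergo a [3,3] shift to the secondary C7 chromate, which is oxidised to the transposed enone and leaves the side chain on sp2 C9.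

Step 10
Reactants: 15 (4aR,8aR)-3,4a,8,8-tetramethyl-4-[4-(trimethylsilyl)but-3-yn-1-yl]-4a,5,6,7,8,8a-hexahydronaphthalen-2(1H)-one
Product: 17 (2R,4aR,8aR)-4-(but-3-yn-1-yl)-3,4a,8,8-tetramethyl-1,2,4a,5,6,7,8,8a-octahydronaphthalen-2-ol, via silyl alkyne alcohol 16 (not isolated)
Conditions: NaBH4, CeCl3·7H2O, MeOH, −20 → 0 °C; then K2CO3, rt
Reagents that add atoms: none
Why: Luche 1,2-reduction should deliver hydride axially to C7 from the face of H5, anti to the angular methyl C20, so the hydroxyl ends cis to C20 (substrate control from C5 and C10); K2CO3 in the same methanol then cleaves the alkynyl C–Si bond (protodesilylation).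

Step 11
Reactants: 17 (2R,4aR,8aR)-4-(but-3-yn-1-yl)-3,4a,8,8-tetramethyl-1,2,4a,5,6,7,8,8a-octahydronaphthalen-2-ol
Product: 20 (1R,4aR,8aR)-1-(but-3-yn-1-yl)-2,5,5,8a-tetramethyl-1,4,4a,5,6,7,8,8a-octahydronaphthalene, via sulfonyl hydrazone 18 (not isolated), via allylic diazene 19 (not isolated)
Conditions: N′-isopropylidene-2-nitrobenzenesulfonohydrazide (IPNBSH), PPh3, DEAD, THF, 0 °C → rt; then CF3CH2OH/H2O 1:1, rt
Reagents that add atoms: none
Why: Myers reductive allylic transposition: Mitsunobu displacement inverts C7, hydrolysis of the hydrazone and loss of sulfinate give the monoalkyl diazene, and its retro-ene loss of N2 should deliver hydrogen suprafacially to C9 on the face of H5 while the alkene moves to C7=C8, which sets C9 with the side chain cis to C20.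

Step 12
Reactants: 20 (1R,4aR,8aR)-1-(but-3-yn-1-yl)-2,5,5,8a-tetramethyl-1,4,4a,5,6,7,8,8a-octahydronaphthalene
Product: 23 (2E)-3-methyl-5-[(1R,4aR,8aR)-2,5,5,8a-tetramethyl-1,4,4a,5,6,7,8,8a-octahydronaphthalen-1-yl]pent-2-en-1-ol, via alkenylalane 21 (not isolated), via lithium alkenylaluminate 22 (not isolated)
Conditions: Me3Al, Cp2ZrCl2 (25 mol %), CH2Cl2, 0 °C → rt; then n-BuLi, THF, −78 °C; (CH2O)n, rt; aqueous work-up
Reagents that add atoms: trimethylaluminium C[Al](C)C; paraformaldehyde, as formaldehyde C=O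
Why: Negishi Cp2ZrCl2-catalysed carboalumination should add methyl and aluminium syn across the terminal alkyne (methyl to C13), and hydroxymethylation of the aluminate with retention fixes the 13E trisubstituted alkene and installs C15.

Step 13
Reactants: 24 16-bromohexadecan-1-ol
Product: 25 [(16-bromohexadecyl)oxy](tert-butyl)dimethylsilane
Conditions: TBSCl, imidazole, DMF, rt
Reagents that add atoms: tert-butyldimethylsilyl chloride CC(C)(C)[Si](C)(C)Cl
Why: Standard silyl ether formation masks the primary hydroxyl for the Grignard step.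

Step 14
Reactants: 25 [(16-bromohexadecyl)oxy](tert-butyl)dimethylsilane; 26 16-bromohexadecanoic acid
Product: 29 32-[(tert-butyldimethylsilyl)oxy]dotriacontanoic acid, via Grignard reagent 27 (not isolated), via chloromagnesium carboxylate 28 (not isolated)
Conditions: 25, Mg, THF, 40 °C; separately 26, MeMgCl (1.0 equiv), THF, −20 °C; combine, Li2CuCl4 (3 mol %), −20 °C → rt; cold dilute HCl
Reagents that add atoms: none
Why: Li2CuCl4-catalysed sp3–sp3 cross-coupling (Kochi coupling) of the alkyl Grignard reagent with the ω-bromo carboxylate, pre-formed with MeMgCl so that no Grignard reagent is spent as base, should join the two C16 halves.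

Step 15
Reactants: 23 (2E)-3-methyl-5-[(1R,4aR,8aR)-2,5,5,8a-tetramethyl-1,4,4a,5,6,7,8,8a-octahydronaphthalen-1-yl]pent-2-en-1-ol; 29 32-[(tert-butyldimethylsilyl)oxy]dotriacontanoic acid
Product: 30 (2E)-3-methyl-5-[(1R,4aR,8aR)-2,5,5,8a-tetramethyl-1,4,4a,5,6,7,8,8a-octahydronaphthalen-1-yl]pent-2-en-1-yl 32-[(tert-butyldimethylsilyl)oxy]dotriacontanoate
Conditions: EDC·HCl, DMAP, CH2Cl2, rt
Reagents that add atoms: none
Why: Steglich carbodiimide esterification of the unhindered primary allylic alcohol under DMAP catalysis should proceed without touching the alkenes.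

Step 16
Reactants: 30 (2E)-3-methyl-5-[(1R,4aR,8aR)-2,5,5,8a-tetramethyl-1,4,4a,5,6,7,8,8a-octahydronaphthalen-1-yl]pent-2-en-1-yl 32-[(tert-butyldimethylsilyl)oxy]dotriacontanoate
Product: 31 (2E)-5-[(1S,4aR,8aR)-2-(hydroxymethyl)-5,5,8a-trimethyl-1,4,4a,5,6,7,8,8a-octahydronaphthalen-1-yl]-3-methylpent-2-en-1-yl 32-[(tert-butyldimethylsilyl)oxy]dotriacontanoate
Conditions: SeO2 (0.5 equiv), t-BuOOH, CH2Cl2, rt
Reagents that add atoms: tert-butyl hydroperoxide CC(C)(C)OO (oxygen passed on through catalytic SeO2, O=[Se]=O)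
Why: Riley allylic oxidation (ene reaction, then [2,3] shift) should attack the electron-rich ring alkene at the methyl on its more substituted carbon (C17), because the ring methine C9 is blocked and the C13=C14 alkene is deactivated by its allylic acyloxy group, as in geranyl acetate.

Step 17
Reactants: 31 (2E)-5-[(1S,4aR,8aR)-2-(hydroxymethyl)-5,5,8a-trimethyl-1,4,4a,5,6,7,8,8a-octahydronaphthalen-1-yl]-3-methylpent-2-en-1-yl 32-[(tert-butyldimethylsilyl)oxy]dotriacontanoate
Product: 32 (2E)-5-[(1S,4aR,8aR)-2-(hydroxymethyl)-5,5,8a-trimethyl-1,4,4a,5,6,7,8,8a-octahydronaphthalen-1-yl]-3-methylpent-2-en-1-yl 32-hydroxydotriacontanoate (CNP0264179.1)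
Conditions: HF·pyridine, pyridine, THF, 0 °C → rt
Reagents that add atoms: none
Why: Fluoride cleavage of the primary silyl ether with buffered HF·pyridine should leave the allylic ester and both alkenes intact.

Compound list
1 | (S)-(+)-carvone, (5S)-2-methyl-5-(prop-1-en-2-yl)cyclohex-2-en-1-one | O=C1C(C)=CC[C@H](C(C)=C)C1 | starting material
2 | lithium (3S)-6-methyl-3-(prop-1-en-2-yl)cyclohexa-1,5-dien-1-olate (kinetic dienolate of 1) | [Li]OC1=C[C@@H](C(C)=C)CC=C1C | intermediate
3 | 6-methylcarvone, (5S)-2,6-dimethyl-5-(prop-1-en-2-yl)cyclohex-2-en-1-one, C6 epimers | O=C1C(C)=CC[C@H](C(C)=C)C1C | intermediate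
4 | lithium (3R)-2,6-dimethyl-3-(prop-1-en-2-yl)cyclohexa-1,5-dien-1-olate (enolate of 3, isopropenyl centre unchanged in space) | [Li]OC1=C(C)[C@@H](C(C)=C)CC=C1C | intermediate
5 | (5R,6S)-6-(hydroxymethyl)-2,6-dimethyl-5-(prop-1-en-2-yl)cyclohex-2-en-1-one (CH2OH trans to isopropenyl) | O=C1C(C)=CC[C@H](C(C)=C)[C@]1(CO)C | intermediate
6 | (1S,6R)-1,3-dimethyl-2-oxo-6-(prop-1-en-2-yl)cyclohex-3-ene-1-carbaldehyde | O=C1C(C)=CC[C@H](C(C)=C)[C@]1(C=O)C | intermediate
7 | acrolein (prop-2-enal) | C=CC=O | starting material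
8 | (4aR,8aS)-1-hydroxy-4,4,7,8a-tetramethyl-8-oxo-1,2,3,4,4a,5,8,8a-octahydronaphthalene-2-carbaldehyde, trans-fused, C1/C2 epimers | O=C1C(C)=CC[C@@H]2C(C)(C)CC(C=O)C(O)[C@@]12C | intermediate
9 | (4aR,8aR)-4,4,7,8a-tetramethyl-8-oxo-3,4,4a,5,8,8a-hexahydronaphthalene-2-carbaldehyde | O=C1C(C)=CC[C@@H]2C(C)(C)CC(C=O)=C[C@@]12C | intermediate
10 | (4aR,8aR)-2,5,5,8a-tetramethyl-4a,5,6,8a-tetrahydronaphthalen-1(4H)-one | O=C1C(C)=CC[C@@H]2C(C)(C)CC=C[C@@]12C | intermediate
11 | (4aR,8aR)-2,5,5,8a-tetramethyl-4a,5,6,7,8,8a-hexahydronaphthalen-1(4H)-one | O=C1C(C)=CC[C@@H]2C(C)(C)CCC[C@@]12C | intermediate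
12 | (4-bromobut-1-yn-1-yl)trimethylsilane | C[Si](C)(C)C#CCCBr | starting material
13 | [4-(trimethylsilyl)but-3-yn-1-yl]magnesium bromide | C[Si](C)(C)C#CCC[Mg]Br | intermediate
14 | (4aR,8aR)-2,5,5,8a-tetramethyl-1-[4-(trimethylsilyl)but-3-yn-1-yl]-1,4,4a,5,6,7,8,8a-octahydronaphthalen-1-ol, carbinol centre undefined | C[Si](C)(C)C#CCCC1(O)C(C)=CC[C@@H]2C(C)(C)CCC[C@@]12C | intermediate
15 | (4aR,8aR)-3,4a,8,8-tetramethyl-4-[4-(trimethylsilyl)but-3-yn-1-yl]-4a,5,6,7,8,8a-hexahydronaphthalen-2(1H)-one | C[Si](C)(C)C#CCCC1=C(C)C(=O)C[C@@H]2C(C)(C)CCC[C@@]12C | intermediate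
16 | (2R,4aR,8aR)-3,4a,8,8-tetramethyl-4-[4-(trimethylsilyl)but-3-yn-1-yl]-1,2,4a,5,6,7,8,8a-octahydronaphthalen-2-ol (OH cis to the angular methyl) | C[Si](C)(C)C#CCCC1=C(C)[C@H](O)C[C@@H]2C(C)(C)CCC[C@@]12C | intermediate
17 | (2R,4aR,8aR)-4-(but-3-yn-1-yl)-3,4a,8,8-tetramethyl-1,2,4a,5,6,7,8,8a-octahydronaphthalen-2-ol | C#CCCC1=C(C)[C@H](O)C[C@@H]2C(C)(C)CCC[C@@]12C | intermediate
18 | N-[(2S,4aR,8aR)-4-(but-3-yn-1-yl)-3,4a,8,8-tetramethyl-1,2,4a,5,6,7,8,8a-octahydronaphthalen-2-yl]-2-nitro-N′-(propan-2-ylidene)benzenesulfonohydrazide | C#CCCC1=C(C)[C@@H](N(N=C(C)C)S(=O)(=O)c3ccccc3[N+](=O)[O-])C[C@@H]2C(C)(C)CCC[C@@]12C | intermediate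
19 | [(2S,4aR,8aR)-4-(but-3-yn-1-yl)-3,4a,8,8-tetramethyl-1,2,4a,5,6,7,8,8a-octahydronaphthalen-2-yl]diazene | C#CCCC1=C(C)[C@@H](N=N)C[C@@H]2C(C)(C)CCC[C@@]12C | intermediate
20 | (1R,4aR,8aR)-1-(but-3-yn-1-yl)-2,5,5,8a-tetramethyl-1,4,4a,5,6,7,8,8a-octahydronaphthalene (side chain cis to the angular methyl) | C#CCC[C@@H]1C(C)=CC[C@@H]2C(C)(C)CCC[C@@]12C | intermediate
21 | dimethyl{(1E)-2-methyl-4-[(1R,4aR,8aR)-2,5,5,8a-tetramethyl-1,4,4a,5,6,7,8,8a-octahydronaphthalen-1-yl]but-1-en-1-yl}alane | C[Al](C)/C=C(\C)CC[C@@H]1C(C)=CC[C@@H]2C(C)(C)CCC[C@@]12C | intermediate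
22 | lithium butyl(dimethyl){(1E)-2-methyl-4-[(1R,4aR,8aR)-2,5,5,8a-tetramethyl-1,4,4a,5,6,7,8,8a-octahydronaphthalen-1-yl]but-1-en-1-yl}aluminate | [Li+].CCCC[Al-](C)(C)/C=C(\C)CC[C@@H]1C(C)=CC[C@@H]2C(C)(C)CCC[C@@]12C | intermediate
23 | ent-labda-7,13E-dien-15-ol, (2E)-3-methyl-5-[(1R,4aR,8aR)-2,5,5,8a-tetramethyl-1,4,4a,5,6,7,8,8a-octahydronaphthalen-1-yl]pent-2-en-1-ol | C/C(=C\CO)CC[C@@H]1C(C)=CC[C@@H]2C(C)(C)CCC[C@@]12C | intermediate
24 | 16-bromohexadecan-1-ol | OCCCCCCCCCCCCCCCCBr | starting material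
25 | [(16-bromohexadecyl)oxy](tert-butyl)dimethylsilane | CC(C)(C)[Si](C)(C)OCCCCCCCCCCCCCCCCBr | intermediate
26 | 16-bromohexadecanoic acid | OC(=O)CCCCCCCCCCCCCCCBr | starting material
27 | {16-[(tert-butyldimethylsilyl)oxy]hexadecyl}magnesium bromide | CC(C)(C)[Si](C)(C)OCCCCCCCCCCCCCCCC[Mg]Br | intermediate
28 | chloromagnesium 16-bromohexadecanoate | Cl[Mg]OC(=O)CCCCCCCCCCCCCCCBr | intermediate
29 | 32-[(tert-butyldimethylsilyl)oxy]dotriacontanoic acid | OC(=O)CCCCCCCCCCCCCCCCCCCCCCCCCCCCCCCO[Si](C)(C)C(C)(C)C | intermediate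
30 | (2E)-3-methyl-5-[(1R,4aR,8aR)-2,5,5,8a-tetramethyl-1,4,4a,5,6,7,8,8a-octahydronaphthalen-1-yl]pent-2-en-1-yl 32-[(tert-butyldimethylsilyl)oxy]dotriacontanoate | C/C(=C\COC(=O)CCCCCCCCCCCCCCCCCCCCCCCCCCCCCCCO[Si](C)(C)C(C)(C)C)CC[C@@H]1C(C)=CC[C@@H]2C(C)(C)CCC[C@@]12C | intermediate
31 | (2E)-5-[(1S,4aR,8aR)-2-(hydroxymethyl)-5,5,8a-trimethyl-1,4,4a,5,6,7,8,8a-octahydronaphthalen-1-yl]-3-methylpent-2-en-1-yl 32-[(tert-butyldimethylsilyl)oxy]dotriacontanoate | C/C(=C\COC(=O)CCCCCCCCCCCCCCCCCCCCCCCCCCCCCCCO[Si](C)(C)C(C)(C)C)CC[C@@H]1C(CO)=CC[C@@H]2C(C)(C)CCC[C@@]12C | intermediate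
32 | (2E)-5-[(1S,4aR,8aR)-2-(hydroxymethyl)-5,5,8a-trimethyl-1,4,4a,5,6,7,8,8a-octahydronaphthalen-1-yl]-3-methylpent-2-en-1-yl 32-hydroxydotriacontanoate (CNP0264179.1) | C/C(=C\COC(=O)CCCCCCCCCCCCCCCCCCCCCCCCCCCCCCCO)CC[C@@H]1C(CO)=CC[C@@H]2C(C)(C)CCC[C@@]12C | target

Total step count: 17.
Longest linear sequence: 15 steps (steps 1–12 and 15–17, from (S)-carvone); steps 13–14 make the acid in a side branch.

Steps most likely to fail

Step 4. The cascade may stop half-way: protonation of the enolate by ethanol can outrun the aldol closure, acrolein can be lost to oligomerisation, and the β-keto aldehyde can lose its formyl group by ethanolysis, so that at best only the C3–C4 bond forms. The fallback sets out from 6 and comes back at 9. The Giese coupling of 6 with acrolein (Fe(acac)3, PhSiH3, EtOH) is run for the open-chain product alone, which is isolated as (1S,6R)-1,3-dimethyl-6-(2-methyl-5-oxopentan-2-yl)-2-oxocyclohex-3-ene-1-carbaldehyde F1. A separate enamine aldol condensation (pyrrolidine, AcOH, benzene, 80 °C) then closes ring A and dehydrates to enal 9; only the chain aldehyde can form an enamine and only the C1 aldehyde lies in six-membered reach.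

Step 11. The Mitsunobu displacement at the hindered C7 carbinol beside a tetrasubstituted alkene may be slow or may run through ionisation (SN1, SN2′ or elimination to a diene), which would erode the transfer of configuration from C7 to C9. The fallback sets out from 16 and comes back at 20. Step 10 is stopped before K2CO3 is added, so that 16 is isolated with its silyl group in place. Formylation (HCO2H, Ac2O, pyridine) gives (2R,4aR,8aR)-3,4a,8,8-tetramethyl-4-[4-(trimethylsilyl)but-3-yn-1-yl]-1,2,4a,5,6,7,8,8a-octahydronaphthalen-2-yl formate F2. Pd(OAc)2 and n-Bu3P in THF at reflux (Tsuji–Mandai formate reduction) follow: zerovalent palladium ionises the formate anti, CO2 is lost, and hydride passes from palladium to the more substituted terminus C9 on the face of H5. This gives trimethyl{4-[(1R,4aR,8aR)-2,5,5,8a-tetramethyl-1,4,4a,5,6,7,8,8a-octahydronaphthalen-1-yl]but-1-yn-1-yl}silane F3, and K2CO3 in MeOH then frees the alkyne to give 20.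

Step 16. Site selectivity of the allylic oxidation may fail: attack at the side-chain allylic positions C12 and C16 or at ring positions C6 and C9, and over-oxidation to the C17 aldehyde, all compete. The fallback sets out from 20 and comes back at 32. The oxidation is moved to alkyne 20, in which C7=C8 is the only alkene (SeO2, t-BuOOH, CH2Cl2), to give [(1S,4aR,8aR)-1-(but-3-yn-1-yl)-5,5,8a-trimethyl-1,4,4a,5,6,7,8,8a-octahydronaphthalen-2-yl]methanol F4. Silylation (TBSCl, imidazole, DMF) gives tert-butyl{[(1S,4aR,8aR)-1-(but-3-yn-1-yl)-5,5,8a-trimethyl-1,4,4a,5,6,7,8,8a-octahydronaphthalen-2-yl]methoxy}dimethylsilane F5. Carboalumination and hydroxymethylation as in step 12 give (2E)-5-[(1S,4aR,8aR)-2-{[(tert-butyldimethylsilyl)oxy]methyl}-5,5,8a-trimethyl-1,4,4a,5,6,7,8,8a-octahydronaphthalen-1-yl]-3-methylpent-2-en-1-ol F6. Esterification with 29 as in step 15 gives (2E)-5-[(1S,4aR,8aR)-2-{[(tert-butyldimethylsilyl)oxy]methyl}-5,5,8a-trimethyl-1,4,4a,5,6,7,8,8a-octahydronaphthalen-1-yl]-3-methylpent-2-en-1-yl 32-[(tert-butyldimethylsilyl)oxy]dotriacontanoate F7, and HF·pyridine removes both silyl groups to give 32.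

Further compounds
F1 | step 4 | (1S,6R)-1,3-dimethyl-6-(2-methyl-5-oxopentan-2-yl)-2-oxocyclohex-3-ene-1-carbaldehyde | O=C1C(C)=CC[C@H](C(C)(C)CCC=O)[C@]1(C=O)C
F2 | step 11 | (2R,4aR,8aR)-3,4a,8,8-tetramethyl-4-[4-(trimethylsilyl)but-3-yn-1-yl]-1,2,4a,5,6,7,8,8a-octahydronaphthalen-2-yl formate | C[Si](C)(C)C#CCCC1=C(C)[C@H](OC=O)C[C@@H]2C(C)(C)CCC[C@@]12C
F3 | step 11 | trimethyl{4-[(1R,4aR,8aR)-2,5,5,8a-tetramethyl-1,4,4a,5,6,7,8,8a-octahydronaphthalen-1-yl]but-1-yn-1-yl}silane | C[Si](C)(C)C#CCC[C@@H]1C(C)=CC[C@@H]2C(C)(C)CCC[C@@]12C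
F4 | step 16 | [(1S,4aR,8aR)-1-(but-3-yn-1-yl)-5,5,8a-trimethyl-1,4,4a,5,6,7,8,8a-octahydronaphthalen-2-yl]methanol | C#CCC[C@@H]1C(CO)=CC[C@@H]2C(C)(C)CCC[C@@]12C
F5 | step 16 | tert-butyl{[(1S,4aR,8aR)-1-(but-3-yn-1-yl)-5,5,8a-trimethyl-1,4,4a,5,6,7,8,8a-octahydronaphthalen-2-yl]methoxy}dimethylsilane | C#CCC[C@@H]1C(CO[Si](C)(C)C(C)(C)C)=CC[C@@H]2C(C)(C)CCC[C@@]12C
F6 | step 16 | (2E)-5-[(1S,4aR,8aR)-2-{[(tert-butyldimethylsilyl)oxy]methyl}-5,5,8a-trimethyl-1,4,4a,5,6,7,8,8a-octahydronaphthalen-1-yl]-3-methylpent-2-en-1-ol | C/C(=C\CO)CC[C@@H]1C(CO[Si](C)(C)C(C)(C)C)=CC[C@@H]2C(C)(C)CCC[C@@]12C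
F7 | step 16 | (2E)-5-[(1S,4aR,8aR)-2-{[(tert-butyldimethylsilyl)oxy]methyl}-5,5,8a-trimethyl-1,4,4a,5,6,7,8,8a-octahydronaphthalen-1-yl]-3-methylpent-2-en-1-yl 32-[(tert-butyldimethylsilyl)oxy]dotriacontanoate | C/C(=C\COC(=O)CCCCCCCCCCCCCCCCCCCCCCCCCCCCCCCO[Si](C)(C)C(C)(C)C)CC[C@@H]1C(CO[Si](C)(C)C(C)(C)C)=CC[C@@H]2C(C)(C)CCC[C@@]12C
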